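## Analysis of the target

Target 25 is a trans-fused eremophilane: ring A is C1–C5/C10 and ring B is C5–C10, with C14 on C5, C15 on C4 and the isopropenyl group C11–C13 on C7. This numbering is used for every decalin below, and α means the face opposite C14. It carries (Z)-hex-2-enoates on O3 and O9 and a free hydroxyl on C8. The seven stereocentres are 3R,4R,5R,7S,8R,9S,10R. In the chair–chair trans-decalin, O3 (α), C15 (β), the isopropenyl group (α) and O9 (α) are equatorial, C14 (β) and H-10 (α) are axial, and only the C8 hydroxyl (α) is axial, cis to both of its neighbours. The sensitive parts are the two (Z)-enoates (E/Z drift, conjugate addition, reduction), the C9 ester next to a free cis C8 hydroxyl (acyl migration under base), and the isopropenyl group, which slides into conjugation whenever C8 is a ketone and C7 is enolised. The difficulties are the quaternary C5 next to the C4 methine, three secondary hydroxyls of which exactly two are acylated, and the axial C14, which screens the β face at C3, C7 and C9; that helps at C4 and C9 and works against C3 and C7. The route rests on one feature: the C3 carbonyl, the C4 methine and quaternary C5 of ring A are a cyclopentanone beside a quaternary carbon with one CH(CH3) unit inserted. Hydrindenedione 1 already holds C5 in the right absolute sense, together with the ring B enone (C8=O, C9=C10) needed for the trans fusion and the C8/C9 oxygens.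

## Retrosynthetic reasoning

25 back to 21 and 22. The two ester C–O bonds at O3 and O9 are cut last, because the enoates survive neither strong base, dissolving metal nor bulky hydride. The (Z)-alkenes are traced to the alkynes of 23, so that the geometry is made by syn hydrogenation (24) and not carried through an acylation. O8 is masked as a robust silyl ether in 21–24 and freed at the very end.

21 back to 19. The three hydroxyls are told apart by history, not by reactivity. O3 and O9 share one labile silyl group in 19 and 20, and O8 appears only when the C8 ketone is reduced, so it can receive a second, more stable silyl group (20) before the first pair is removed.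

19 back to 18. The C8–H bond is cut. The forward step must deliver hydride along the equatorial trajectory to give the axial alcohol, which a bulky borohydride does on a cyclohexanone flanked by two equatorial substituents.

18 back to 15 and 16. The C7–C11 bond is cut next to the C8 carbonyl. The bond must be made from the α face and the product must not be re-enolised, because protonation of the derived dienolate would decide C7 again and would open the way to the conjugated 7(11)-enone. A neutral palladium coupling of the Δ7 enol silane 15 (from ketone 13) meets both conditions.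

13 back to 9 via 12. The C9–O bond is cut. Only the Δ8 enol silane 9 allows oxidation at C9, and a trans-decalin-8-one enolises towards C7, so this enol derivative has to come from reduction of the C9=C10 enone and not from the ketone.

9 back to 7. The C10–H and C3–H bonds are cut together. Dissolving-metal reduction gives the trans ring fusion and leaves the C8 enolate. The same medium reduces the C3 ketone under thermodynamic control to the equatorial 3α-alkoxide. A hydride reagent would approach C3 from the equatorial side, because the axial path is blocked by C14, and would give mainly the wrong epimer.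

7 back to 5 via 6. The C4–H bond is cut. In the octalenedione the equatorial preference of a C4 methyl is small (C10 is trigonal and the equatorial methyl is gauche to both C14 and C6), so base equilibration is not relied on. The bromomethyl group of 5 is eliminated to the exocyclic enone 6, and hydrogen is added from the open α face.

5 back to 3 (key disconnection). The C4–C5 bond is cut and the C3–C5 bond restored, which contracts ring A to the cyclopentane of 3. Forward, a bromonium ion on the vinyl group triggers a 1,2-shift of C5 from C3 to C4. This makes ring A, the C3 carbonyl and the future C15 in one step and keeps C5 intact.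

3 back to 1 and 2. The C3–C4 bond is cut. A chemoselective 1,2-addition of a vinyl nucleophile to the saturated ketone of 1 gives the precursor in one step.

## Alternatives that were turned down

Alternative 1: Both rings are cut at once, at C9–C10 and C4–C5, back to an open chain. Forward, an alkylaluminium chloride activates a C9 aldehyde, C10 of an E-trisubstituted alkene attacks it, and the C5 cation is trapped by C4 of a C3 enol silyl ether, giving the trans-decalin A1. Its strength is convergence: two rings and the centres C4, C5, C9 and C10 in one step. On one point it is better than the chosen route: A1 arrives with O8 silylated, O9 free and C3 a ketone, so the hydroxyl differentiation that costs three protecting-group steps here is built in. Against it, the chain holds an aldehyde and an enol silane that can react directly (an intramolecular Mukaiyama aldol from C4 to C9 also closes a six-membered ring), and the isopropenyl group can undergo a carbonyl-ene reaction with the activated aldehyde. The terminating bond joins the tertiary C5 cation to C4, the most hindered bond of the skeleton, and the cis C14/C15 relation depends on enol ether geometry transmitted through a chair–chair transition state. The chain, with C7 and C8 set acyclically, needs a long preparation, and A1 still needs the equatorial C3 alcohol. The chosen route is longer after the key step, but its single rearrangement starts from a commercial bicycle and every later centre is set on a rigid decalin.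

Alternative 2: The C5–C10 bond is cut through a [3,3] shift. Forward, the silyl ketene acetal of an alkenyl δ-lactone undergoes Ireland–Claisen rearrangement, breaking O–C3, forming C5–C10 and contracting the lactone to the ring A cyclohexene acid A2. On the quaternary centre this is the stronger method: the ring-constrained transition state transfers chirality to the C5/C10 pair predictably and does not depend on migratory aptitude or on a chiral-pool bicycle. Against it, A2 holds only ring A and two of the seven stereocentres. Ring B must still be closed between the carboxyl carbon C9 and the side chain, C7, C8 and C9 must be functionalised, and C3/C4 must be set from the C3=C4 alkene, whose faces are poorly differentiated until ring B exists. The chosen route reaches the full bicycle with C5 and a usable ring B enone in two steps, and offers that step economy in place of a de novo quaternary centre.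

Alternative 3: Ring A is cut at C4–C5 and C1–C10. Forward, a protonated chiral oxazaborolidine Lewis acid catalyses endo Diels–Alder addition of a 2-silyloxydiene to the methyl-bearing double bond of a methoxyquinone, giving the cis-fused adduct A3. It is stronger on catalysis and on centres per step: C4, C5 and C10 are set at once under catalyst control, with C3 already a masked ketone. Against it for this target, A3 is cis-fused, so C10 must be epimerised beside the C9 carbonyl, with an uncertain equilibrium next to an angular methyl. It also carries a surplus carbonyl at C6, neopentyl to C5, that has to be removed. Ring B is an ene-dione whose C6 and C9 carbonyls and C8 enol ether must be told apart before the isopropenyl group and the C8/C9 alcohols can be placed, and the diene must be steered to the more substituted quinone alkene. The chosen precursor has exactly the oxidation pattern needed (C3 and C8 carbonyls, C9=C10) and no surplus oxygen, so fewer corrective redox steps are needed, at the price of setting the centres one by one.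

Key step: step 2

## Route

Step 1
Reactants: 1 (S)-7a-methyl-2,3,7,7a-tetrahydro-1H-indene-1,5(6H)-dione; 2 vinylmagnesium bromide
Product: 3 (1R,7aS)-1-ethenyl-1-hydroxy-7a-methyl-1,2,3,6,7,7a-hexahydro-5H-inden-5-one (the C3 vinyl carbinol; hydroxyl β, vinyl α)
Conditions: anhydrous CeCl3, THF, −78 °C, 1.1 equiv of 2; then H2O
Reagents that add atoms: none
Why: 1,2-Addition of an organocerium reagent; the non-conjugated cyclopentanone carbonyl is more electrophilic than the enone carbonyl and the weakly basic cerium reagent adds without enolisation. Attack anti to the angular methyl puts the vinyl group α; this centre disappears in step 2.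

Step 2
Reactants: 3 the C3 vinyl carbinol
Product: 5 15-bromo-11,12,13-trinoreremophil-9-ene-3,8-dione (4β-bromomethyl, 5β-methyl), via bromonium ion 4 (not isolated)
Conditions: NBS (1.1 equiv), CH2Cl2/(CF3)2CHOH, 0 °C, dark
Reagents that add atoms: N-bromosuccinimide, O=C1CCC(=O)N1Br
Why: NBS transfers Br+ to the vinyl group of 3, the only electron-rich alkene (the enone alkene is deactivated), to give bromonium ion 4. The C3–C5 σ bond, aligned with the breaking C4–Br bond, shifts to the internal carbon C4 anti to bromine while the hydroxyl oxygen becomes the C3 carbonyl and its proton goes to succinimide; this is the halonium-induced semipinacol rearrangement, the known one-carbon enlargement of 1-vinylcycloalkanols to 2-(halomethyl)cycloalkanones. Ring A is therefore closed by a 1,2-alkyl shift, not by a cyclisation: the C3–C5 bond is exchanged for C4–C5 and the cyclopentane becomes the cyclohexanone. C5 migrates with retention, so the quaternary centre keeps the configuration of 1. The new centre C4 is set by the reacting rotamer of the vinyl group: with the C–O bond in the inside position and bromine anti to the migrating bond the bromomethyl group should end β, but the centre is expendable because step 3 flattens it. The step needs C5 to migrate and not C2; the fully substituted carbon supports the electron-deficient bridged transition state better than a methylene. It also needs the shift to outrun capture of 4 by a nucleophile, which the non-nucleophilic, ionising solvent favours; carbonyl formation supplies the driving force, since five-to-six enlargement releases little strain.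

Step 3
Reactants: 5 the bromomethyl diketone
Product: 6 11,12,13-trinoreremophila-4(15),9-diene-3,8-dione (4-methylene, 5β-methyl)
Conditions: DBU (1.2 equiv), CH2Cl2, 0 °C; used directly
Reagents that add atoms: none
Why: E1cB elimination of HBr from a β-bromo ketone; it removes the C4 centre, so either C4 epimer of 5 converges on 6. The exocyclic enone is hindered by C5 but is still hydrogenated at once to avoid dimerisation.

Step 4
Reactants: 6 the exocyclic enone
Product: 7 11,12,13-trinoreremophil-9-ene-3,8-dione (4β,5β-dimethyl)
Conditions: H2 (1 atm), RhCl(PPh3)3 (5 mol%), benzene, rt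
Reagents that add atoms: none
Why: Homogeneous hydrogenation reduces the 1,1-disubstituted exocyclic alkene and leaves the trisubstituted ring B enone. Hydrogen reaches C4 from the α face, away from the axial C14 on the neighbouring carbon, so C15 ends β and cis to C14.

Step 5
Reactants: 7 the dimethyl enedione
Product: 9 3α,8-bis(trimethylsilyloxy)-11,12,13-trinoreremophil-8-ene (10α-H), via dilithium enolate alkoxide 8 (not isolated)
Conditions: Li (4.2 equiv), t-BuOH (2.0 equiv), NH3/THF, −78 °C; NH3 removed; then TMSCl, Et3N, THF, 0 °C
Reagents that add atoms: chlorotrimethylsilane, C[Si](C)(C)Cl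
Why: Dissolving-metal (Birch-type) reduction does two jobs: the enone is reduced with axial protonation at C10 from the α face, which gives the trans fusion and the C8(9) lithium enolate, and the C3 ketone is reduced under thermodynamic control to the equatorial 3α-alkoxide. Silylation of 8 then fixes the enol double bond at C8–C9 and caps O3.

Step 6
Reactants: 9 the bis(trimethylsilyl) enol ether
Product: 12 3α,9α-dihydroxy-11,12,13-trinoreremophilan-8-one, via silyloxy epoxide 10 (not isolated), via bis(trimethylsilyl) ketol 11 (not isolated)
Conditions: mCPBA, NaHCO3, CH2Cl2, −20 °C; then 1 M HCl, THF, 0 °C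
Reagents that add atoms: 3-chloroperoxybenzoic acid, OOC(=O)c1cccc(Cl)c1
Why: Rubottom oxidation; the peracid epoxidises the enol silane on the α face because C14 is 1,3 to C9 and screens the β face, epoxide 10 opens with 1,4-silyl shift to 11, and acid removes both trimethylsilyl groups. The 9α-hydroxyl is equatorial, so it is also the stable epimer beside the ketone.

Step 7
Reactants: 12 the dihydroxy ketone
Product: 13 3α,9α-bis(triethylsilyloxy)-11,12,13-trinoreremophilan-8-one
Conditions: TESCl, imidazole, DMAP (cat.), DMF, rt
Reagents that add atoms: chlorotriethylsilane, CC[Si](Cl)(CC)CC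
Why: Standard silylation of two secondary hydroxyls. O3 and O9 are the two oxygens to be acylated and can share one group, while C8 stays marked as the ketone.

Step 8
Reactants: 13 the bis(triethylsilyl) ketone
Product: 15 3α,9α-bis(triethylsilyloxy)-8-(trimethylsilyloxy)-11,12,13-trinoreremophil-7-ene, via lithium enolate 14 (not isolated)
Conditions: LiN(i-Pr)2, THF, −78 °C; then TMSCl, Et3N, −78 to 0 °C; used crude
Reagents that add atoms: chlorotrimethylsilane, C[Si](C)(C)Cl
Why: Kinetic deprotonation by a hindered amide removes a C7 proton, since the C9 methine is shielded by its silyloxy group. O-silylation then gives the Δ7 enol silane regioselectively.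

Step 9
Reactants: 15 the Δ7 enol silane; 16 2-bromopropene
Product: 18 3α,9α-bis(triethylsilyloxy)eremophil-11-en-8-one (7α-isopropenyl), via tributyltin enolate 17 (not isolated)
Conditions: Bu3SnF (1.2 equiv), PdCl2[P(o-tolyl)3]2 (5 mol%), 16 (3 equiv), toluene, 80 °C, sealed tube
Reagents that add atoms: none
Why: Palladium-catalysed coupling of a tin enolate with a 1-bromoalkene: Bu3SnF converts 15 into 17, zerovalent palladium inserts into the C–Br bond of 16, and transmetalation followed by reductive elimination forms C7–C11. Palladium binds C7 on the α face, away from the syn-axial C14, so the isopropenyl group ends 7α (equatorial). The medium is not basic, so 18 is not re-enolised and neither epimerises nor slides into conjugation.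

Step 10
Reactants: 18 the isopropenyl ketone
Product: 19 3α,9α-bis(triethylsilyloxy)eremophil-11-en-8α-ol
Conditions: LiBH(s-Bu)3, THF, −78 °C; then aq. NH4Cl
Reagents that add atoms: none
Why: The bulky borohydride attacks C8 along the equatorial trajectory, because the axial one is blocked by H-6α and H-10α, and gives the axial 8α-alcohol. The low temperature and low basicity leave C7 untouched.

Step 11
Reactants: 19 the C8 alcohol
Product: 20 8α-(tert-butyldimethylsilyloxy)-3α,9α-bis(triethylsilyloxy)eremophil-11-ene
Conditions: TBSOTf, 2,6-lutidine, CH2Cl2, −20 to 0 °C
Reagents that add atoms: tert-butyldimethylsilyl trifluoromethanesulfonate, CC(C)(C)[Si](C)(C)OS(=O)(=O)C(F)(F)F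
Why: A silyl triflate silylates even a hindered axial hydroxyl. The tert-butyldimethylsilyl ether is far more acid-stable than the two triethylsilyl ethers, which is the basis of the differentiation.

Step 12
Reactants: 20 the tris-silyl ether
Product: 21 8α-(tert-butyldimethylsilyloxy)eremophil-11-ene-3α,9α-diol
Conditions: PPTS (cat.), MeOH/CH2Cl2, 0 °C to rt
Reagents that add atoms: none
Why: Mild acid methanolysis cleaves triethylsilyl ethers much faster than a secondary tert-butyldimethylsilyl ether, so only O3 and O9 are exposed.

Step 13
Reactants: 21 the 3,9-diol; 22 hex-2-ynoic acid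
Product: 23 8α-(tert-butyldimethylsilyloxy)eremophil-11-ene-3α,9α-diyl bis(hex-2-ynoate)
Conditions: 22 (3 equiv), DCC, DMAP (cat.), CH2Cl2, −20 to 0 °C
Reagents that add atoms: none
Why: Steglich esterification of both equatorial hydroxyls. The alkynoic acid is used because, unlike a (Z)-enoic acid, it has no alkene geometry to lose under acyl-transfer catalysis.

Step 14
Reactants: 23 the bis-alkynoate
Product: 24 8α-(tert-butyldimethylsilyloxy)eremophil-11-ene-3α,9α-diyl bis[(Z)-hex-2-enoate]
Conditions: H2 (1 atm), 5% Pd/CaCO3 poisoned with Pb(OAc)2, quinoline, EtOAc, rt; stopped after 2 equiv H2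
Reagents that add atoms: none
Why: Syn semihydrogenation of both conjugated alkynes on lead-poisoned palladium gives the (Z)-enoates. The 1,1-disubstituted isopropenyl alkene is taken up much more slowly on this catalyst.

Step 15
Reactants: 24 the silylated diester
Product: 25 8α-hydroxyeremophil-11-ene-3α,9α-diyl bis[(Z)-hex-2-enoate] (CNP0420276.1; 3R,4R,5R,7S,8R,9S,10R)
Conditions: HF·pyridine, pyridine, THF, 0 °C to rt
Reagents that add atoms: none
Why: Fluoride cleavage of the silyl ether under weakly acidic, buffered conditions, which should neither isomerise the (Z)-enoates nor cause acyl migration from O9 to O8.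

## Compound list

1 | (S)-7a-methyl-2,3,7,7a-tetrahydro-1H-indene-1,5(6H)-dione | C[C@]12CCC(=O)C=C1CCC2=O | starting material
2 | vinylmagnesium bromide | C=C[Mg]Br | starting material
3 | (1R,7aS)-1-ethenyl-1-hydroxy-7a-methyl-1,2,3,6,7,7a-hexahydro-5H-inden-5-one | C=C[C@]1(O)CCC2=CC(=O)CC[C@]12C | intermediate
4 | bromonium ion on the vinyl group of 3 | C1[Br+][C@H]1[C@]2(O)CCC3=CC(=O)CC[C@]23C | intermediate (not isolated)
5 | 15-bromo-11,12,13-trinoreremophil-9-ene-3,8-dione (4β-bromomethyl, 5β-methyl) | O=C1CCC2=CC(=O)CC[C@]2(C)[C@H]1CBr | intermediate
6 | 11,12,13-trinoreremophila-4(15),9-diene-3,8-dione | C=C1C(=O)CCC2=CC(=O)CC[C@]12C | intermediate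
7 | 11,12,13-trinoreremophil-9-ene-3,8-dione (4β,5β-dimethyl) | C[C@H]1C(=O)CCC2=CC(=O)CC[C@]12C | intermediate
8 | dilithium 3α-oxido-11,12,13-trinoreremophil-8-en-8-olate | C[C@H]1[C@H](O[Li])CC[C@H]2C=C(O[Li])CC[C@]12C | intermediate (not isolated)
9 | 3α,8-bis(trimethylsilyloxy)-11,12,13-trinoreremophil-8-ene | C[C@H]1[C@H](O[Si](C)(C)C)CC[C@H]2C=C(O[Si](C)(C)C)CC[C@]12C | intermediate
10 | 8α,9α-epoxy-3α,8β-bis(trimethylsilyloxy)-11,12,13-trinoreremophilane | C[C@H]1[C@H](O[Si](C)(C)C)CC[C@H]2[C@@H]3O[C@]3(O[Si](C)(C)C)CC[C@]12C | intermediate (not isolated)
11 | 3α,9α-bis(trimethylsilyloxy)-11,12,13-trinoreremophilan-8-one | C[C@H]1[C@H](O[Si](C)(C)C)CC[C@H]2[C@H](O[Si](C)(C)C)C(=O)CC[C@]12C | intermediate (not isolated)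
12 | 3α,9α-dihydroxy-11,12,13-trinoreremophilan-8-one | C[C@H]1[C@H](O)CC[C@H]2[C@H](O)C(=O)CC[C@]12C | intermediate
13 | 3α,9α-bis(triethylsilyloxy)-11,12,13-trinoreremophilan-8-one | C[C@H]1[C@H](O[Si](CC)(CC)CC)CC[C@H]2[C@H](O[Si](CC)(CC)CC)C(=O)CC[C@]12C | intermediate
14 | lithium 3α,9α-bis(triethylsilyloxy)-11,12,13-trinoreremophil-7-en-8-olate | C[C@H]1[C@H](O[Si](CC)(CC)CC)CC[C@H]2[C@H](O[Si](CC)(CC)CC)C(O[Li])=CC[C@]12C | intermediate (not isolated)
15 | 3α,9α-bis(triethylsilyloxy)-8-(trimethylsilyloxy)-11,12,13-trinoreremophil-7-ene | C[C@H]1[C@H](O[Si](CC)(CC)CC)CC[C@H]2[C@H](O[Si](CC)(CC)CC)C(O[Si](C)(C)C)=CC[C@]12C | intermediate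
16 | 2-bromopropene | C=C(C)Br | starting material
17 | tributyltin 3α,9α-bis(triethylsilyloxy)-11,12,13-trinoreremophil-7-en-8-olate | C[C@H]1[C@H](O[Si](CC)(CC)CC)CC[C@H]2[C@H](O[Si](CC)(CC)CC)C(O[Sn](CCCC)(CCCC)CCCC)=CC[C@]12C | intermediate (not isolated)
18 | 3α,9α-bis(triethylsilyloxy)eremophil-11-en-8-one (7α-isopropenyl) | C[C@H]1[C@H](O[Si](CC)(CC)CC)CC[C@H]2[C@H](O[Si](CC)(CC)CC)C(=O)[C@H](C(C)=C)C[C@]12C | intermediate
19 | 3α,9α-bis(triethylsilyloxy)eremophil-11-en-8α-ol | C[C@H]1[C@H](O[Si](CC)(CC)CC)CC[C@H]2[C@H](O[Si](CC)(CC)CC)[C@H](O)[C@H](C(C)=C)C[C@]12C | intermediate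
20 | 8α-(tert-butyldimethylsilyloxy)-3α,9α-bis(triethylsilyloxy)eremophil-11-ene | C[C@H]1[C@H](O[Si](CC)(CC)CC)CC[C@H]2[C@H](O[Si](CC)(CC)CC)[C@H](O[Si](C)(C)C(C)(C)C)[C@H](C(C)=C)C[C@]12C | intermediate
21 | 8α-(tert-butyldimethylsilyloxy)eremophil-11-ene-3α,9α-diol | C[C@H]1[C@H](O)CC[C@H]2[C@H](O)[C@H](O[Si](C)(C)C(C)(C)C)[C@H](C(C)=C)C[C@]12C | intermediate
22 | hex-2-ynoic acid | CCCC#CC(=O)O | starting material
23 | 8α-(tert-butyldimethylsilyloxy)eremophil-11-ene-3α,9α-diyl bis(hex-2-ynoate) | C[C@H]1[C@H](OC(=O)C#CCCC)CC[C@H]2[C@H](OC(=O)C#CCCC)[C@H](O[Si](C)(C)C(C)(C)C)[C@H](C(C)=C)C[C@]12C | intermediate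
24 | 8α-(tert-butyldimethylsilyloxy)eremophil-11-ene-3α,9α-diyl bis[(Z)-hex-2-enoate] | C[C@H]1[C@H](OC(=O)/C=C\CCC)CC[C@H]2[C@H](OC(=O)/C=C\CCC)[C@H](O[Si](C)(C)C(C)(C)C)[C@H](C(C)=C)C[C@]12C | intermediate
25 | 8α-hydroxyeremophil-11-ene-3α,9α-diyl bis[(Z)-hex-2-enoate] (CNP0420276.1) | C=C(C)[C@@H]1C[C@]2(C)[C@@H](C)[C@H](OC(=O)/C=C\CCC)CC[C@H]2[C@H](OC(=O)/C=C\CCC)[C@@H]1O | target

## Step count and least certain steps

Total step count: 15. Longest linear sequence: 15 steps (1 to 25); 2, 16 and 22 enter as purchased reagents.

Step 2 (key step). The most likely failure is interception of the bromonium ion before the shift: bromohydrin or bromo-ether formation, or closure by the neighbouring hydroxyl. The cationic carbon is only secondary and the five-to-six enlargement is not strain-driven. Partial migration of C2 and radical allylic bromination of the enone are lesser risks. Fallback: starting from 3, hydroxyl-directed epoxidation of the vinyl group (VO(acac)2, t-BuOOH) would give the oxiranyl carbinol F1. A Lewis acid (BF3·OEt2, −78 °C) would then trigger the semipinacol rearrangement of this 2,3-epoxy alcohol, with the same C3-to-C4 shift of C5, to the 4-(hydroxymethyl) diketone F2. Mesylation and elimination (MsCl, Et3N) returns the route at 6.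

Step 9. The hindered secondary tin enolate may transmetalate slowly, so that β-hydride loss from the palladium enolate or simple protodesilylation back to 13 takes over; prolonged heating could also move the alkene into conjugation. Fallback: starting from 13, the cerium enolate (LiN(i-Pr)2, then CeCl3) is added to acetone, the electrophile approaching C7 anti to C14, to give the aldol F3. LiBH(s-Bu)3 reduces C8 to the axial alcohol of diol F4, and one equivalent of TBSOTf at −78 °C silylates the secondary hydroxyl to give the tertiary alcohol F5. Syn dehydration with methyl N-(triethylammoniosulfonyl)carbamate should remove a methyl hydrogen rather than the shielded axial H-7 and returns the route at 20.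

Step 5. Two reductions share one flask, so the balance of proton donor is delicate: excess alcohol protonates the C8 enolate and leads to over-reduction, too little leaves the C3 ketone to be enolised, with loss of the C4 configuration. Fallback: starting from 7, NaBH4 (MeOH/CH2Cl2, −40 °C) reduces only the saturated ketone, from the equatorial side, to the axial 3β-alcohol F6. Mitsunobu inversion with 4-nitrobenzoic acid gives the 3α-ester F7, and methanolysis (K2CO3, MeOH) gives the 3α-hydroxy enone F8. Reduction of F8 with Li/NH3 and one equivalent of t-BuOH, then TMSCl/Et3N, returns the route at 9.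

Step 1. Competing 1,2-addition at the enone carbonyl, or double addition, would erode chemoselectivity, since the saturated ketone is neopentyl. Fallback: starting from 1, the enone is masked as its dienol ether F9 (HC(OEt)3, TsOH, EtOH), as is done for steroidal enediones. The vinylcerium reagent is then added to the only remaining ketone to give carbinol F10, and aqueous oxalic acid releases the enone, returning the route at 3.

Step 14. Over-reduction to hexanoates, slow uptake at one of the two alkynes, or partial hydrogenation of the isopropenyl group would give inseparable mixtures at the penultimate stage. Fallback: 22 is semihydrogenated first, on the same poisoned catalyst, to (Z)-hex-2-enoic acid F11. Diol 21 is then acylated with F11 by Yamaguchi esterification (2,4,6-trichlorobenzoyl chloride, Et3N, then DMAP), which returns the route at 24 without passing through 23.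

## Further compounds

F1 | step 2 | (1S,7aS)-1-hydroxy-7a-methyl-1-(oxiran-2-yl)-1,2,3,6,7,7a-hexahydro-5H-inden-5-one (either epimer at the oxirane carbon) | C1OC1[C@]2(O)CCC3=CC(=O)CC[C@]23C
F2 | step 2 | 15-hydroxy-11,12,13-trinoreremophil-9-ene-3,8-dione (either C4 epimer) | O=C1CCC2=CC(=O)CC[C@]2(C)C1CO
F3 | step 9 | 11-hydroxy-3α,9α-bis(triethylsilyloxy)eremophilan-8-one | C[C@H]1[C@H](O[Si](CC)(CC)CC)CC[C@H]2[C@H](O[Si](CC)(CC)CC)C(=O)[C@H](C(C)(C)O)C[C@]12C
F4 | step 9 | 3α,9α-bis(triethylsilyloxy)eremophilane-8α,11-diol | C[C@H]1[C@H](O[Si](CC)(CC)CC)CC[C@H]2[C@H](O[Si](CC)(CC)CC)[C@H](O)[C@H](C(C)(C)O)C[C@]12C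
F5 | step 9 | 8α-(tert-butyldimethylsilyloxy)-3α,9α-bis(triethylsilyloxy)eremophilan-11-ol | C[C@H]1[C@H](O[Si](CC)(CC)CC)CC[C@H]2[C@H](O[Si](CC)(CC)CC)[C@H](O[Si](C)(C)C(C)(C)C)[C@H](C(C)(C)O)C[C@]12C
F6 | step 5 | 3β-hydroxy-11,12,13-trinoreremophil-9-en-8-one | C[C@H]1[C@@H](O)CCC2=CC(=O)CC[C@]12C
F7 | step 5 | 8-oxo-11,12,13-trinoreremophil-9-en-3α-yl 4-nitrobenzoate | C[C@H]1[C@H](OC(=O)c3ccc(cc3)[N+](=O)[O-])CCC2=CC(=O)CC[C@]12C
F8 | step 5 | 3α-hydroxy-11,12,13-trinoreremophil-9-en-8-one | C[C@H]1[C@H](O)CCC2=CC(=O)CC[C@]12C
F9 | step 1 | (7aS)-5-ethoxy-7a-methyl-2,6,7,7a-tetrahydro-1H-inden-1-one | CCOC1=CC2=CCC(=O)[C@@]2(C)CC1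
F10 | step 1 | (1R,7aS)-5-ethoxy-1-ethenyl-7a-methyl-2,6,7,7a-tetrahydro-1H-inden-1-ol | CCOC1=CC2=CC[C@@](O)(C=C)[C@@]2(C)CC1
F11 | step 14 | (Z)-hex-2-enoic acid | CCC/C=C\C(=O)O
A1 | alternative 1 | 8α-(tert-butyldimethylsilyloxy)-9α-hydroxyeremophil-11-en-3-one | C=C(C)[C@@H]1C[C@]2(C)[C@@H](C)C(=O)CC[C@H]2[C@H](O)[C@@H]1O[Si](C)(C)C(C)(C)C
A2 | alternative 2 | 2-[3-(tert-butyldimethylsilyloxy)propyl]-2,3-dimethylcyclohex-3-ene-1-carboxylic acid (ring A acid, carboxyl carbon = C9) | OC(=O)[C@@H]1CCC=C(C)[C@@]1(C)CCCO[Si](C)(C)C(C)(C)C
A3 | alternative 3 | cis-fused 3-(tert-butyldimethylsilyloxy)-8-methoxy-11,12,13-trinoreremophila-2,7-diene-6,9-dione | O=C1C=C(OC)C(=O)[C@H]2CC=C(O[Si](C)(C)C(C)(C)C)[C@@H](C)[C@@]12C
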